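From its first reading at 0.833 d the teal flask held substrate at 54.3 %, and at 6.00 d it read 53.7 %, so I could not share your hunch that it was merely slow. I wrote the balance of the partner, the limiting reagent here.

| flask | substrate | partner | remark | time |
|---|---|---|---|---|
| teal | 0.90 M | 0.80 equiv | the very flask that is asked about, followed so far |  |
| blue | 0.90 M | 1.6 equiv | run made earlier |  |
| flask | 0.90 M | 0.800 equiv |  | 15 d |

| run | time / d | first product / % | other mono adduct / % | substrate / % |
|---|---|---|---|---|
| teal | 0.833 | 40.3 | 3.7 | 54.3 |
| teal | 1.67 | 39.8 | 3.2 | 52.9 |
| teal | 2.50 | 40.5 | 3.0 | 54.0 |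
| teal | 3.00 | 40.4 | 3.0 | 53.8 |
| teal | 4.00 | 40.6 | 2.3 | 54.0 |
| teal | 5.00 | 40.9 | 2.6 | 54.0 |
| teal | 6.00 | 40.9 | 2.7 | 53.7 |
| blue | 0.833 | 63.8 | 1.8 | 24.5 |
| blue | 1.25 | 65.0 | 2.5 | 22.7 |
| blue | 2.08 | 64.5 | 2.6 | 22.9 |
| blue | 3.00 | 64.6 | 3.0 | 23.9 |
| blue | 5.00 | 65.0 | 1.9 | 23.3 |
| blue | 6.00 | 63.7 | 1.9 | 22.5 |
| blue | 10.0 | 65.2 | 3.6 | 22.2 |

(each reading ± 0.5 percentage points)

1. at 15 d, what has stopped the reaction, if anything has (the partner has run out first / all of the substrate has reacted / it is still moving)
2. first product at 15 d, in percent of the substrate charged
3. other mono adduct at 15 d, in percent of the substrate charged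

- on the list of suspects stand: partner + other mono adduct -> bis adduct; partner + first product -> bis adduct; substrate + partner -> first product; substrate + partner -> other mono adduct; partner -> decomposed reagent
- the reaction counts as stopped when no species that holds the substrate changes by six tenths of a point or more over the second half of the time

Each substrate consumed holds a partner and each bis adduct holds a second, with bis adduct found by difference. At 6.00 d the teal run had consumed 46.3 % of the substrate and carried 2.70 % as bis adduct. Its capture share φ, the partner found bound divided by the partner charged, therefore read 61.2 %. With substrate flat I counted no free partner, and so I booked the other 38.8 % of the charge as decomposed reagent. The blue run, with twice the partner, gave φ of 54.2 % and was also flat, with substrate reading 22.2 % at 10.0 d.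

The forecast for 15 d was that the partner has run out first, with first product at 40.6 % (40 % to 41.2 %) and other mono adduct at 2.8 % (2.3 % to 3.3 %). Its ground was this: “Reagent decomposition therefore kills the reaction early, with substrate still present.”

The flask gave the same ending, that the partner has run out first, with first product at 40.6 % and other mono adduct at 2.81 %.

    partner + other mono adduct → bis adduct (k = 0.00450 M⁻¹ min⁻¹)
    partner + first product → bis adduct (k = 2.50 × 10⁻⁴ M⁻¹ min⁻¹)
    substrate + partner → first product (k = 0.00280 M⁻¹ min⁻¹)
    substrate + partner → other mono adduct (k = 3.00 × 10⁻⁴ M⁻¹ min⁻¹)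
    partner → decomposed reagent (k = 0.00140 min⁻¹)

At 0.110 d the asked flask used partner 1.4 times as fast for first product as for decomposition, and by 1.50 d its partner stood at 0.0914 % of the charge. The 0.280 M of decomposed reagent in that flask puts φ at 61.2 %, and the neighbour at 2.2 M of substrate, with 0.388 M of decomposed reagent, reaches φ of 77.9 %, higher than the 61.2 % read from the teal run, with first product of 50.1 %.

Readings and results stem from a simulated flask from invented constants; noise was put on by code.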